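(The numbers of this flask were chosen freely; the flask was simulated.)

In a one-step world the starting material becomes intermediate and the first nucleophile catches every intermediate, so the target stops at the first nucleophile's charge, 90.0% of the starting material. The real flasks have more steps:

| setting | east | south | north-west |
|---|---|---|---|
| starting material | 12 mM | 12 mM | 12 mM |
| first nucleophile | 0.900 equiv | 0.900 equiv | 0.900 equiv |
| second nucleophile | 1.20 equiv | 1.20 equiv | 1.20 equiv |
| protic impurity | 6.00 mM | 6.00 mM | 6.00 mM |
| temperature | 120 °C | 90 °C | 105 °C |
| time | 4.0 h | 4.0 h | 4.0 h |

    second nucleophile + intermediate → other capture product (k1 = 1400 M⁻¹ h⁻¹, Ea1 = 57.0 kJ mol⁻¹)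
    starting material + protic impurity → quenched substrate (k2 = 1100 M⁻¹ h⁻¹, Ea2 = 44.0 kJ mol⁻¹)
    first nucleophile + intermediate → target (k3 = 700 M⁻¹ h⁻¹, Ea3 = 59.0 kJ mol⁻¹)
    intermediate → solvolysis product (k4 = 3.0 h⁻¹, Ea4 = 113 kJ mol⁻¹)
    starting material → intermediate (k5 = 1.0 h⁻¹, Ea5 = 120 kJ mol⁻¹)
    (constants at 90 °C)

- all constants are for 90 °C and move with temperature by the activation energies

1. the best flask by amount of target, in percent of the starting material charged; "all alike" if 1.5 percentage points covers them all (east / south / north-west / all alike)
2. amount of target at the end, in percent of the starting material charged, east
3. amount of target at the end, in percent of the starting material charged, south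
4. amount of target at the end, in percent of the starting material charged, north-west

We follow one molecule and ask for its chance at each fork. We take the nucleophiles at their charged concentrations, so that each capture is pseudo-first-order and a fork is a ratio of rates per hour. South runs at the reference temperature. For east, each constant's factor is that of the ionisation step raised to the ratio of the activation energies.

First we add solvolysis. In east the first nucleophile takes intermediate at 33.6 h⁻¹ against 52.2 h⁻¹ for solvolysis. In south the same pair is 7.56 h⁻¹ against 3.00 h⁻¹.

Next we add the second nucleophile, at 85.1 h⁻¹ in east and 20.2 h⁻¹ in south. The target's part of these three rates is the capture share.

Last we add the quench, an earlier fork. Dividing the two loss rates of the starting material gives the amount ionised as a·ln(c(protic impurity) at the start / c(protic impurity) now), where a is the ionisation constant over the quench constant. That a is 6.21 mM in east and 0.909 mM in south. We reckon as if conversion were complete, since the ionisation constant times the run is 4.00 even in south. The amount ionised plus the impurity consumed then equals the charge. Solving this by repeated substitution gives 7.72 mM ionised in east and 6.01 mM in south.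

| chance of one molecule | east | south |
|---|---|---|
| target against solvolysis | 39.2% | 71.6% |
| capture share, second nucleophile added | 19.7% | 24.6% |
| ionised share | 64.3% | 50.1% |
| product of the last two | 12.6% | 12.3% |

That product is the target chance: the ionised share times the capture share. East has the smaller capture share and the larger ionised share, and the products come out close. They differ by 0.30 percentage points, against a margin of 1.5 points. Our reckoning covers these two temperatures, and north-west lies between them, so we expect flasks that count as equal.

The forecast says all alike, with 12.8% for east, 12.6% for south and 12.5% for north-west, on the grounds that “Higher temperature beats quenching but loses to solvolysis, and the two cancel”.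

The simulation gives all alike: 12.8% in east, 12.6% in south and 12.5% in north-west.

East's result stands 0.20 points above its target chance. In east, the conversion of second nucleophile and intermediate into other capture product and the conversion of starting material and protic impurity into quenched substrate act together as part of what holds the target down: with the first conversion taken away the target there reaches 23.0%, and with the second taken away 19.9%. A flask like east but with 0.480 equiv of second nucleophile keeps east's quenched substrate at 35.6%, so its ionised share stands and its capture share rises, giving a target chance of 18.0%. That flask ends with 17.6% target.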